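## The problem

The target **26** is methyl (13S)-6β-acetoxy-8α-hydroxylabdan-15-oate: a trans-fused decalin (ring A = C1–C5 and C10, ring B = C5–C10) with a five-carbon ester chain on C9. Ring A is bare, but it flanks the ring fusion with the gem-dimethyl carbon C4 and the all-carbon quaternary stereocentre C10, so the C5–C10 bond lies between two fully substituted carbons and is hard to form by a late intermolecular coupling. Ring B carries four further stereocentres: C5 (H α), C6 (axial β-acetate), C8 (tertiary carbinol, OH α and equatorial, methyl β and axial) and C9 (chain β, cis to the C10 methyl). The axial methyls on C10, C4 and C8 screen the β face of ring B, so C10, once set, can control C6 and C8, and C5 can be corrected through a C6 carbonyl. C9 has to be set together with C10, and C13 lies on a flexible chain beyond the reach of any ring centre and must come from the chiral pool. The fragile elements are the 1,3-oxygen pair (a β-hydroxy ketone at the C6-ketone stage, open to dehydration and retro-aldol cleavage), the crowded axial acetate, the methyl ester (no strong hydride or hydroxide) and any silyl enol ether carried along the way. The enabling feature is that C10 bears its methyl cis to C11 on C9 and is bonded to C5, whose neighbour C6 carries oxygen: C9–C10 is the retron of an (E)-β-methyl enal, C5–C6(O)–C7–C8 that of a 2-oxygenated diene, and C1–C4 ties the two together.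

## Retrosynthesis

**C6 oxygen (26 → 25 → 24).** The acetyl C–O bond is cut first, giving diol **25**, and the C6 carbinol is read as the ketone **24**. The acetate is put on last so that an axial ester never meets base, and the ketone is the natural handle because its β face is blocked by three syn-axial methyl groups. Hydride delivery from the C8 hydroxyl was weighed, but that hydroxyl is equatorial and anti-periplanar to the C7–C6 bond and cannot reach C6; plain substrate control leads to the same 6β-alcohol. The forward steps need a small borohydride that spares the ester, and an acylation that distinguishes the secondary from the tertiary hydroxyl.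

**C8 oxygen (24 → 23 → 22).** The C8–O bond is traced to the α-epoxide **23** (C7–O cut reductively) and this to the 7-en-6-one **22**. Adding a methyl group to a C8 ketone would require telling two ring B carbonyls apart and controlling a face next to the C9 chain; direct conjugate hydration of the enone is reversible. **22** has two stereocentres fewer and an epimerisable C5. The forward steps need epoxidation from the α face and a ring opening that does not dehydrate the product.

**Enone and side chain (22 → 21 → 20 → 15 + 18).** The C7=C8 unsaturation is taken back to the C6=C7 silyl enol ether **21**, which is what a 2-silyloxydiene leaves behind after cycloaddition. The chain is cut at C11–C12 (olefination, then hydrogenation), giving aldehyde **15** and phosphonium salt **18**. This cut leaves a formyl group on C9, the activator a dienophile needs, and isolates C13 in a four-carbon piece that comes in two steps from hemiester **16** through iodide **17**. A C9–C11 cut would mean alkylation next to the quaternary C10, and a C12–C13 cut an sp3–sp3 coupling at a stereocentre. The chain is attached and saturated before the enone is made, because in **22** the C9 hydrogen is vinylogously acidic and an adjacent C11=C12 bond would invite conjugation.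

**Both rings (15 → 14).** C5–C10 and C8–C9 are cut together, opening rings A and B to the achiral trienal **14**. No other cut removes both rings, the quaternary centre and three further stereocentres at once. The forward reaction must control the enal face (chiral boron Lewis acid), place the formyl group endo, and tolerate a silyl dienol ether.

**Trienal (14 → 13 → 12 → 11 → 9 → 7 + 8).** The enal is taken back through allylic alcohol **13** to the ester **12**, so that C11 is a robust ester while the ketone is enolised. The dienol ether comes from enone **11**, and the C7=C8 bond from aldol **9**, i.e. methyl ketone **7** and acetaldehyde **8**. The forward steps need enolisation at C5 rather than C17, and a Z enol ether that places the tether on the outside of the diene.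

**Chain assembly (7 → 3 + 5; 3 → 1 + 2; 5 → 4).** C1–C10 is cut as an sp3–sp2 coupling between the terminal alkene **3** and the (E)-enol triflate **5** (from ethyl acetoacetate **4**). This fixes the (E)-trisubstituted alkene by stereoretention instead of by a poorly selective ketone olefination. C3–C4 is cut as conjugate allylation of mesityl oxide **1** by allyltrimethylsilane **2**, which builds the gem-dimethyl carbon in one step.

## Roads not taken

Alternative 1: Ring A is cut at C4–C5 on a cyclohexadiene whose quaternary carbon is C10; a boron Lewis acid opens a chain epoxide at C4 and one of two diastereotopic enol ether carbons closes ring A, giving dione **A1** after hydrolysis. Its merits are real: absolute control comes from an epoxide of reliable configuration, C10 is set by desymmetrisation, and ring B arrives oxygenated at exactly C6 and C8. For this target, however, the C3 hydroxyl of **A1** is superfluous and costs a deoxygenation. The two carbonyls must be told apart for methyl addition at C8. The C9 chain must be attached at a methylene that lies between a carbonyl and the quaternary C10, while the 1,3-dione enolises toward C7 instead. In reliability of the asymmetric step this road is better than the chosen one. The chosen plan sets against it that C9, its one-carbon handle and the C5/C10 relationship all come from the ring-forming step, with no oxygen to remove.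

Alternative 2: Ring B is cut at C8–C9; a phosphine-ligated divalent palladium catalyst cycloisomerises a 1,7-enyne on a preformed ring A to diene **A2**, which already carries the whole chain and the 6β-acetate. The endgame is clearly shorter than the chosen one: Markovnikov hydration of the exocyclic alkene and hydrogenation of the 11-ene, against seven steps after the key step here. The weak points are as follows. C9 is created next to the quaternary C10 by the ene step, with only substrate control. Closing a six-membered ring onto a trisubstituted alkene is the harder case for this cycloisomerisation. The hydration must choose both the right alkene and the α face. The substrate needs C5, C6, C10 and C13 in place beforehand, and a ring A made by cycloaddition leaves unsaturation to erase in a ring that is bare in **26**. The chosen plan sets against the shorter endgame that C5, C9 and C10 come from one catalyst-controlled event on an achiral chain, and that C6 and C8 are set on a ring whose β face is blocked.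

Alternative 3: Ring B is cut at C6–C7; an iron salt and a hydroperoxide turn a ring A aldehyde into an acyl radical that closes 6-endo onto an isopropenyl group, and the C8 radical is capped as peroxide **A3**. **A3** is **24** in masked form, so the endgame (O–O reduction, ketone reduction, acetylation) is the shortest of all, and ring closure and C8 oxygenation coincide. The cost is shifted into the precursor: a cyclohexane with C5, C10 and the exocyclic C9 stereocentre already correct. In the key step the acyl radical can lose CO, 5-exo closure competes with 6-endo, and the face of oxygen capture at a planar tertiary radical rests on conformation alone. The chosen plan is longer after the key step, but its C8 oxygen is delivered by an ionic addition with a predictable face, and its ring stereocentres do not have to be made beforehand.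

Key step: step 9

**Assumptions and conventions.**
- Labdane numbering is used throughout. "Labd-" in a name implies the normal ring configuration (5α-H, 9α-H, 10β-methyl) with C17 on C8 β unless stated.
- The facial sense of the catalyst in step 9 is taken from the usual binding model of enals to protonated B-aryl oxazaborolidines (aldehyde on the convex face of boron, formyl C–H toward the ring oxygen, s-trans enal stacked on the neighbouring phenyl group). On that model the catalyst from (R)-α,α-diphenylprolinol leaves open the Re face of C10, which leads to **15**. The assignment would be checked on **15** before material is carried on; the enantiomeric catalyst is the remedy if the sense is reversed.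
- Hemiester **16** is taken as a purchasable compound.
- Aldol **9** forms as a racemate at its carbinol carbon; that centre is removed in step 5.

## Route

Step 1
Reactants: 1 mesityl oxide; 2 allyltrimethylsilane
Product: 3 4,4-dimethylhept-6-en-2-one
Conditions: TiCl4, CH2Cl2, −78 °C; H2O
Reagents that add atoms: none
Why: Hosomi–Sakurai conjugate allylation: the TiCl4-bound enone is attacked at its β-carbon by the allylsilane, a standard way to make a quaternary carbon from a β,β-disubstituted enone; this forms C3–C4 and the gem-dimethyl carbon.

Step 2
Reactants: 4 ethyl acetoacetate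
Product: 5 ethyl (2E)-3-(trifluoromethanesulfonyloxy)but-2-enoate
Conditions: Tf2O, aq Me4NOH, hexanes, 5 °C
Reagents that add atoms: trifluoromethanesulfonic anhydride, O=S(=O)(OS(=O)(=O)C(F)(F)F)C(F)(F)F
Why: O-triflation of the β-keto ester enolate; with the non-chelating tetramethylammonium counter-ion the enolate reacts in its extended form and gives the (E)-enol triflate, the isomer whose coupling with retention places the incoming chain trans to the ester.

Step 3
Reactants: 3 4,4-dimethylhept-6-en-2-one; 5 ethyl (2E)-3-(trifluoromethanesulfonyloxy)but-2-enoate
Product: 7 ethyl (2E)-3,7,7-trimethyl-9-oxodec-2-enoate, via B-alkyl-9-BBN adduct 6 (not isolated)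
Conditions: 9-BBN, THF, 0 °C → rt; then 5, PdCl2(dppf) (5 mol %), aq K3PO4, DMF, rt
Reagents that add atoms: none
Why: Anti-Markovnikov hydroboration of the monosubstituted alkene (faster than reduction of the hindered methyl ketone by this borane), then B-alkyl Suzuki–Miyaura coupling with the enol triflate with retention of geometry; this forms C1–C10 and fixes the (E)-trisubstituted alkene.

Step 4
Reactants: 7 ethyl (2E)-3,7,7-trimethyl-9-oxodec-2-enoate; 8 acetaldehyde
Product: 9 ethyl (2E)-11-hydroxy-3,7,7-trimethyl-9-oxododec-2-enoate
Conditions: LiN(i-Pr)2, THF, −78 °C; then MeCHO, −78 °C; aq NH4Cl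
Reagents that add atoms: none
Why: Kinetic lithium enolate formation at the methyl group (the other α-position is neopentyl, and the conjugated ester is less acidic and a poor electrophile at −78 °C) followed by aldol addition; the new carbinol centre is racemic and disappears in step 5.

Step 5
Reactants: 9 ethyl (2E)-11-hydroxy-3,7,7-trimethyl-9-oxododec-2-enoate
Product: 11 ethyl (2E,10E)-3,7,7-trimethyl-9-oxododeca-2,10-dienoate, via mesylate 10 (not isolated)
Conditions: MsCl, Et3N, CH2Cl2, 0 °C; then DBU, rt
Reagents that add atoms: none
Why: Mesylation and E1cB elimination complete the aldol condensation under mild conditions and give the thermodynamically preferred (E)-enone.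

Step 6
Reactants: 11 ethyl (2E,10E)-3,7,7-trimethyl-9-oxododeca-2,10-dienoate
Product: 12 ethyl (2E,8Z,10E)-9-(tert-butyldimethylsilyloxy)-3,7,7-trimethyldodeca-2,8,10-trienoate
Conditions: TBSOTf, Et3N, CH2Cl2, −78 → 0 °C
Reagents that add atoms: tert-butyldimethylsilyl trifluoromethanesulfonate, CC(C)(C)[Si](C)(C)OS(=O)(=O)C(F)(F)F
Why: Soft enolisation of the enone at the α′ carbon (C5) gives the cross-conjugated 2-silyloxydiene; the Z enol ether is favoured because the E isomer would press the quaternary C4 against the propenyl group (A(1,3) strain), and Z places the tether on the outside of the diene; the ester is not enolised under these conditions.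

Step 7
Reactants: 12 ethyl (2E,8Z,10E)-9-(tert-butyldimethylsilyloxy)-3,7,7-trimethyldodeca-2,8,10-trienoate
Product: 13 (2E,8Z,10E)-9-(tert-butyldimethylsilyloxy)-3,7,7-trimethyldodeca-2,8,10-trien-1-ol
Conditions: i-Bu2AlH, CH2Cl2, −78 °C; aq KNaC4H4O6
Reagents that add atoms: none
Why: 1,2-Reduction of the enoate to the allylic alcohol; silyl enol ethers are inert to aluminium hydrides and the tartrate work-up is not acidic.

Step 8
Reactants: 13 (2E,8Z,10E)-9-(tert-butyldimethylsilyloxy)-3,7,7-trimethyldodeca-2,8,10-trien-1-ol
Product: 14 (2E,8Z,10E)-9-(tert-butyldimethylsilyloxy)-3,7,7-trimethyldodeca-2,8,10-trienal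
Conditions: MnO2, CH2Cl2, rt
Reagents that add atoms: none
Why: Heterogeneous, neutral MnO2 oxidation is selective for the allylic alcohol, keeps the (E)-geometry and leaves the silyl dienol ether untouched.

Step 9
Reactants: 14 (2E,8Z,10E)-9-(tert-butyldimethylsilyloxy)-3,7,7-trimethyldodeca-2,8,10-trienal
Product: 15 (1S,2S,4aS,8aS)-4-(tert-butyldimethylsilyloxy)-2,5,5,8a-tetramethyl-1,2,4a,5,6,7,8,8a-octahydronaphthalene-1-carbaldehyde
Conditions: B-(o-tolyl)oxazaborolidine from (R)-α,α-diphenylprolinol (20 mol %), Tf2NH (18 mol %), CH2Cl2, −78 → −40 °C
Reagents that add atoms: none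
Why: The cationic boron Lewis acid binds the formyl oxygen of 14 and lowers the enal LUMO; C5, the nucleophilic terminus of the 2-silyloxydiene, attacks the β-carbon C10 and C8–C9 closes in an asynchronous concerted [4+2] (a stepwise Mukaiyama–Michael and ring-closure sequence would give the same adduct). The closest known reactions are oxazaborolidinium-catalysed Diels–Alder additions of enals to 2-silyloxydienes and Lewis-acid-catalysed type 1 intramolecular Diels–Alder reactions of 1,7,9-decatrienals. Ring A closes as the six-membered carbocycle completed by the C1–C4 tether when C5–C10 forms, and ring B closes as the cyclohexene of the [4+2] when C8–C9 forms. C9 and C10 are related (formyl cis to the C10 methyl) by suprafacial addition to the (E)-dienophile, and their absolute configuration comes from the catalyst, which leaves the Re face of C10 open. C5 ends trans to the C10 methyl through the transition state with the formyl group endo and the tether exo; the C8 methyl ends cis to the formyl group by the (E)-propenyl terminus and the endo rule, and C8 is flattened again in step 14. The step needs face selectivity (catalyst), endo selectivity (Lewis-acid-bound formyl; an exo leak gives the 5,8-diepimer, whose C5 can be equilibrated later through the C6 ketone) and a diene with its tether outside (the Z enol ether from step 6). The silyl enol ether should survive because the temperature is low and the triflimide counter-ion is not nucleophilic.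

Step 10
Reactants: 16 (3S)-5-methoxy-3-methyl-5-oxopentanoic acid
Product: 17 methyl (3R)-4-iodo-3-methylbutanoate
Conditions: PhI(OAc)2, I2, PhH, hν, reflux
Reagents that add atoms: iodine, II
Why: Hunsdiecker-type iododecarboxylation through the acyl hypoiodite: the carboxyl radical loses CO2 and the primary radical is trapped by iodine; the stereocentre is β to the radical and untouched (the descriptor becomes R only through the priority change).

Step 11
Reactants: 17 methyl (3R)-4-iodo-3-methylbutanoate
Product: 18 [(2R)-4-methoxy-2-methyl-4-oxobutyl]triphenylphosphonium iodide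
Conditions: PPh3, MeCN, reflux
Reagents that add atoms: triphenylphosphine, c1ccc(cc1)P(c1ccccc1)c1ccccc1
Why: SN2 quaternisation of the phosphine by the primary iodide; β-branching slows it, hence the heating, and the ester is inert.

Step 12
Reactants: 15 (1S,2S,4aS,8aS)-4-(tert-butyldimethylsilyloxy)-2,5,5,8a-tetramethyl-1,2,4a,5,6,7,8,8a-octahydronaphthalene-1-carbaldehyde; 18 [(2R)-4-methoxy-2-methyl-4-oxobutyl]triphenylphosphonium iodide
Product: 20 methyl (11Z,13R)-6-(tert-butyldimethylsilyloxy)labda-6,11-dien-15-oate, via ylide 19 (not isolated)
Conditions: NaN(SiMe3)2, THF, −78 → 0 °C; then 15, −78 °C → rt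
Reagents that add atoms: none
Why: Wittig olefination with a non-stabilised ylide (the phosphonium α-position is far more acidic than the ester α-position, so 19 forms cleanly); the alkene geometry is irrelevant, and enolisation of the aldehyde at C9 would only return the more stable equatorial formyl epimer. C13 is untouched.

Step 13
Reactants: 20 methyl (11Z,13R)-6-(tert-butyldimethylsilyloxy)labda-6,11-dien-15-oate
Product: 21 methyl (13S)-6-(tert-butyldimethylsilyloxy)labd-6-en-15-oate
Conditions: H2 (1 atm), Pt/C, EtOAc, Et3N (trace), rt
Reagents that add atoms: none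
Why: Heterogeneous hydrogenation of the disubstituted alkene; platinum is preferred to palladium to limit double bond migration toward C13, and the hindered trisubstituted silyl enol ether is expected to survive, the trace of amine guarding it against acid.

Step 14
Reactants: 21 methyl (13S)-6-(tert-butyldimethylsilyloxy)labd-6-en-15-oate
Product: 22 methyl (13S)-6-oxolabd-7-en-15-oate
Conditions: Pd(OAc)2 (1.1 equiv), MeCN, rt → 40 °C
Reagents that add atoms: none
Why: Saegusa–Ito oxidation: the palladium enolate forms at C7 on the open α face and syn β-hydride elimination of the C8 hydrogen (α) gives the 7-en-6-one; C8 carries the only β-hydrogen, so the position of the new double bond is fixed.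

Step 15
Reactants: 22 methyl (13S)-6-oxolabd-7-en-15-oate
Product: 23 methyl (13S)-7α,8α-epoxy-6-oxolabdan-15-oate
Conditions: t-BuOOH, BnMe3N+ OH− (cat.), THF, 0 °C → rt
Reagents that add atoms: tert-butyl hydroperoxide, CC(C)(C)OO
Why: Weitz–Scheffer nucleophilic epoxidation: the peroxide anion adds to C8 from the α face, anti to the axial C10 methyl, and the enolate closes the epoxide on the same face, which sets C8 with oxygen α and methyl β; any 5β epimer present should equilibrate to the trans-fused ketone under the base.

Step 16
Reactants: 23 methyl (13S)-7α,8α-epoxy-6-oxolabdan-15-oate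
Product: 24 methyl (13S)-8α-hydroxy-6-oxolabdan-15-oate
Conditions: SmI2, THF/MeOH, −90 °C
Reagents that add atoms: none
Why: Reduction of the α,β-epoxy ketone by SmI2: the ketyl cleaves the C7–O bond and the samarium enolate is protonated by methanol; the C8–O bond is never broken, so C8 keeps its configuration, and the low temperature suppresses dehydration.

Step 17
Reactants: 24 methyl (13S)-8α-hydroxy-6-oxolabdan-15-oate
Product: 25 methyl (13S)-6β,8α-dihydroxylabdan-15-oate
Conditions: NaBH4, MeOH, −20 → 0 °C
Reagents that add atoms: none
Why: Borohydride reduction under substrate control: the axial (β) trajectory at C6 is blocked by the syn-axial methyl groups on C4, C8 and C10, so hydride enters from the α face and gives the axial 6β-alcohol; the methyl ester is not reduced, and the cold, short reaction limits retro-aldol cleavage.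

Step 18
Reactants: 25 methyl (13S)-6β,8α-dihydroxylabdan-15-oate
Product: 26 methyl (13S)-6β-acetoxy-8α-hydroxylabdan-15-oate
Conditions: Ac2O, DMAP, pyridine, rt
Reagents that add atoms: acetic anhydride, CC(=O)OC(C)=O
Why: DMAP-catalysed acetylation; the secondary alcohol, although axial, is acylated faster than the tertiary C8 hydroxyl, which needs more forcing conditions.

## Compound list

1 | mesityl oxide (4-methylpent-3-en-2-one) | CC(C)=CC(C)=O | starting material
2 | allyltrimethylsilane | C=CC[Si](C)(C)C | starting material
3 | 4,4-dimethylhept-6-en-2-one | CC(=O)CC(C)(C)CC=C | intermediate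
4 | ethyl acetoacetate | CCOC(=O)CC(C)=O | starting material
5 | ethyl (2E)-3-(trifluoromethanesulfonyloxy)but-2-enoate | CCOC(=O)/C=C(\C)OS(=O)(=O)C(F)(F)F | intermediate
6 | 7-(9-borabicyclo[3.3.1]nonan-9-yl)-4,4-dimethylheptan-2-one | CC(=O)CC(C)(C)CCCB1C2CCCC1CCC2 | intermediate (not isolated)
7 | ethyl (2E)-3,7,7-trimethyl-9-oxodec-2-enoate | CCOC(=O)/C=C(\C)CCCC(C)(C)CC(C)=O | intermediate
8 | acetaldehyde | CC=O | starting material
9 | ethyl (2E)-11-hydroxy-3,7,7-trimethyl-9-oxododec-2-enoate (racemic at C11 of the chain) | CCOC(=O)/C=C(\C)CCCC(C)(C)CC(=O)CC(C)O | intermediate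
10 | ethyl (2E)-11-(methanesulfonyloxy)-3,7,7-trimethyl-9-oxododec-2-enoate | CCOC(=O)/C=C(\C)CCCC(C)(C)CC(=O)CC(C)OS(C)(=O)=O | intermediate (not isolated)
11 | ethyl (2E,10E)-3,7,7-trimethyl-9-oxododeca-2,10-dienoate | CCOC(=O)/C=C(\C)CCCC(C)(C)CC(=O)/C=C/C | intermediate
12 | ethyl (2E,8Z,10E)-9-(tert-butyldimethylsilyloxy)-3,7,7-trimethyldodeca-2,8,10-trienoate | CCOC(=O)/C=C(\C)CCCC(C)(C)/C=C(\O[Si](C)(C)C(C)(C)C)/C=C/C | intermediate
13 | (2E,8Z,10E)-9-(tert-butyldimethylsilyloxy)-3,7,7-trimethyldodeca-2,8,10-trien-1-ol | OC/C=C(\C)CCCC(C)(C)/C=C(\O[Si](C)(C)C(C)(C)C)/C=C/C | intermediate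
14 | (2E,8Z,10E)-9-(tert-butyldimethylsilyloxy)-3,7,7-trimethyldodeca-2,8,10-trienal | O=C/C=C(\C)CCCC(C)(C)/C=C(\O[Si](C)(C)C(C)(C)C)/C=C/C | intermediate (key step precursor)
15 | (1S,2S,4aS,8aS)-4-(tert-butyldimethylsilyloxy)-2,5,5,8a-tetramethyl-1,2,4a,5,6,7,8,8a-octahydronaphthalene-1-carbaldehyde (trans-fused; labdane terms: 5α-H, 8β-methyl, 9β-formyl, 10β-methyl, C6=C7 silyl enol ether) | O=C[C@@H]1[C@@]2(C)CCCC(C)(C)[C@@H]2C(O[Si](C)(C)C(C)(C)C)=C[C@@H]1C | intermediate (key step product)
16 | (3S)-5-methoxy-3-methyl-5-oxopentanoic acid (methyl hydrogen (S)-3-methylglutarate) | COC(=O)C[C@@H](C)CC(=O)O | starting material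
17 | methyl (3R)-4-iodo-3-methylbutanoate | COC(=O)C[C@@H](C)CI | intermediate
18 | [(2R)-4-methoxy-2-methyl-4-oxobutyl]triphenylphosphonium iodide | COC(=O)C[C@@H](C)C[P+](c1ccccc1)(c1ccccc1)c1ccccc1.[I-] | intermediate
19 | methyl (3R)-3-methyl-4-(triphenylphosphoranylidene)butanoate | COC(=O)C[C@@H](C)C=P(c1ccccc1)(c1ccccc1)c1ccccc1 | intermediate (not isolated)
20 | methyl (11Z,13R)-6-(tert-butyldimethylsilyloxy)labda-6,11-dien-15-oate (5α-H, 8α-H, 9α-H, 10β-methyl) | COC(=O)C[C@@H](C)/C=C\[C@@H]1[C@@]2(C)CCCC(C)(C)[C@@H]2C(O[Si](C)(C)C(C)(C)C)=C[C@@H]1C | intermediate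
21 | methyl (13S)-6-(tert-butyldimethylsilyloxy)labd-6-en-15-oate (5α-H, 8α-H, 9α-H) | COC(=O)C[C@@H](C)CC[C@@H]1[C@@]2(C)CCCC(C)(C)[C@@H]2C(O[Si](C)(C)C(C)(C)C)=C[C@@H]1C | intermediate
22 | methyl (13S)-6-oxolabd-7-en-15-oate (5α-H, 9α-H) | COC(=O)C[C@@H](C)CC[C@@H]1[C@@]2(C)CCCC(C)(C)[C@@H]2C(=O)C=C1C | intermediate
23 | methyl (13S)-7α,8α-epoxy-6-oxolabdan-15-oate | COC(=O)C[C@@H](C)CC[C@@H]1[C@@]2(C)CCCC(C)(C)[C@@H]2C(=O)[C@H]3O[C@@]13C | intermediate
24 | methyl (13S)-8α-hydroxy-6-oxolabdan-15-oate | COC(=O)C[C@@H](C)CC[C@@H]1[C@@]2(C)CCCC(C)(C)[C@@H]2C(=O)C[C@@]1(C)O | intermediate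
25 | methyl (13S)-6β,8α-dihydroxylabdan-15-oate | COC(=O)C[C@@H](C)CC[C@@H]1[C@@]2(C)CCCC(C)(C)[C@@H]2[C@H](O)C[C@@]1(C)O | intermediate
26 | methyl (13S)-6β-acetoxy-8α-hydroxylabdan-15-oate; methyl (3S)-5-[(1R,2R,4R,4aS,8aS)-4-acetoxy-2-hydroxy-2,5,5,8a-tetramethyldecahydronaphthalen-1-yl]-3-methylpentanoate | COC(=O)C[C@@H](C)CC[C@@H]1[C@@]2(C)CCCC(C)(C)[C@@H]2[C@H](OC(C)=O)C[C@@]1(C)O | target

## Step count and risk

Total: 18 steps. Longest linear sequence: 15 steps (1, 3–9, 12–18); step 2 and steps 10–11 are side branches.

**Step 9 (key step).** The most likely failure is a stalled or poorly face-selective cycloaddition. A β,β-disubstituted enal binds the catalyst weakly and reacts slowly, which leaves time for protodesilylation of the dienol ether or for a Mukaiyama–Michael addition that stops at the open-chain stage. A reversed sense of induction would be answered simply with the enantiomeric catalyst. The fallback for low selectivity gives up catalyst control and resolves through the side chain. From **14**, an achiral aluminium Lewis acid (Me2AlCl, CH2Cl2, −78 °C) would give the racemic cycloadduct, that is **15** together with its mirror image, (1R,2R,4aR,8aR)-4-(tert-butyldimethylsilyloxy)-2,5,5,8a-tetramethyl-1,2,4a,5,6,7,8,8a-octahydronaphthalene-1-carbaldehyde F1. Wittig reaction of the mixture with ylide **19** would give **20** and its diastereomer, methyl (11Z,13R)-6-(tert-butyldimethylsilyloxy)-ent-labda-6,11-dien-15-oate F2. The two are diastereomers and would be separated by chromatography, so the route is rejoined at **20**.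

**Step 6.** The most likely failure is loss of regiocontrol in the enolisation: deprotonation at C17 gives the linear dienol ether, because the C5 hydrogens are neopentyl. The fallback moves the enolisation to an ester-free intermediate, where irreversible kinetic deprotonation by a lithium amide can be used. From **3**, aldol addition to **8** (LiN(i-Pr)2, THF, −78 °C) would give 2-hydroxy-6,6-dimethylnon-8-en-4-one F3, and acid-catalysed dehydration (TsOH, PhH, reflux) would give (2E)-6,6-dimethylnona-2,8-dien-4-one F4. Enolisation with LiN(i-Pr)2 and TBSCl in THF/HMPA at −78 °C would give tert-butyl{[(2E,4Z)-6,6-dimethylnona-2,4,8-trien-4-yl]oxy}dimethylsilane F5. Hydroboration of its terminal alkene with 9-BBN would give 9-[(5Z,7E)-6-(tert-butyldimethylsilyloxy)-4,4-dimethylnona-5,7-dien-1-yl]-9-borabicyclo[3.3.1]nonane F6, and Suzuki–Miyaura coupling with **5** returns to **12**.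

**Step 3.** The most likely failure is competing reduction of the methyl ketone by the borane during hydroboration. The fallback replaces the borane by a ketone-tolerant organozinc. From **3**, radical anti-Markovnikov addition of HBr (dibenzoyl peroxide, hexane) would give 7-bromo-4,4-dimethylheptan-2-one F7. Zinc insertion (Zn, LiCl, THF) would give bromo(4,4-dimethyl-6-oxoheptyl)zinc F8, and Negishi coupling with **5** (Pd(PPh3)4, THF) returns to **7** with the same retention of the (E)-geometry.

**Step 12.** The most likely failure is enolisation of the hindered, α-branched aldehyde by the basic, bulky ylide instead of addition. The fallback builds the chain in three steps with a small ylide and sets C13 by catalysis. From **15**, methylenation (Ph3P=CH2, THF) would give tert-butyldimethyl(13,14,15,16-tetranorlabda-6,11-dien-6-yloxy)silane F9. Hydroboration with 9-BBN would give its 12-(9-borabicyclo[3.3.1]nonan-9-yl) derivative F10. Suzuki–Miyaura coupling with methyl (2E)-3-(trifluoromethanesulfonyloxy)but-2-enoate F11 (made from methyl acetoacetate as in step 2) would give methyl (13E)-6-(tert-butyldimethylsilyloxy)labda-6,13-dien-15-oate F12. Asymmetric conjugate reduction with copper hydride (Cu(OAc)2, a chiral bisphosphine of the enantiomer that gives 13S, polymethylhydrosiloxane, t-BuOH) returns to **21**.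

**Step 15.** The most likely failure is slow or unselective epoxidation: C8 is a fully substituted β-carbon next to the branched C9, and deprotonation at C9 or C17 can deconjugate the enone under the basic conditions. The fallback brings the oxygen in through boron. From **22**, copper-catalysed conjugate borylation from the α face (B2pin2, CuCl, NaOt-Bu, Xantphos, MeOH, THF) would give methyl (13S)-6-oxo-8α-(4,4,5,5-tetramethyl-1,3,2-dioxaborolan-2-yl)labdan-15-oate F13. Oxidation with NaBO3, with retention at C8, returns to **24** and bypasses **23**.

## Further compounds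

F1 | step 9 | (1R,2R,4aR,8aR)-4-(tert-butyldimethylsilyloxy)-2,5,5,8a-tetramethyl-1,2,4a,5,6,7,8,8a-octahydronaphthalene-1-carbaldehyde (enantiomer of 15) | O=C[C@H]1[C@]2(C)CCCC(C)(C)[C@H]2C(O[Si](C)(C)C(C)(C)C)=C[C@H]1C
F2 | step 9 | methyl (11Z,13R)-6-(tert-butyldimethylsilyloxy)-ent-labda-6,11-dien-15-oate (diastereomer of 20 with the mirror-image decalin) | COC(=O)C[C@@H](C)/C=C\[C@H]1[C@]2(C)CCCC(C)(C)[C@H]2C(O[Si](C)(C)C(C)(C)C)=C[C@H]1C
F3 | step 6 | 2-hydroxy-6,6-dimethylnon-8-en-4-one (racemic) | CC(O)CC(=O)CC(C)(C)CC=C
F4 | step 6 | (2E)-6,6-dimethylnona-2,8-dien-4-one | C/C=C/C(=O)CC(C)(C)CC=C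
F5 | step 6 | tert-butyl{[(2E,4Z)-6,6-dimethylnona-2,4,8-trien-4-yl]oxy}dimethylsilane | C=CCC(C)(C)/C=C(\O[Si](C)(C)C(C)(C)C)/C=C/C
F6 | step 6 | 9-[(5Z,7E)-6-(tert-butyldimethylsilyloxy)-4,4-dimethylnona-5,7-dien-1-yl]-9-borabicyclo[3.3.1]nonane | B1(CCCC(C)(C)/C=C(\O[Si](C)(C)C(C)(C)C)/C=C/C)C2CCCC1CCC2
F7 | step 3 | 7-bromo-4,4-dimethylheptan-2-one | CC(=O)CC(C)(C)CCCBr
F8 | step 3 | bromo(4,4-dimethyl-6-oxoheptyl)zinc | CC(=O)CC(C)(C)CCC[Zn]Br
F9 | step 12 | tert-butyldimethyl(13,14,15,16-tetranorlabda-6,11-dien-6-yloxy)silane (5α-H, 8α-H, 9α-H) | C=C[C@@H]1[C@@]2(C)CCCC(C)(C)[C@@H]2C(O[Si](C)(C)C(C)(C)C)=C[C@@H]1C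
F10 | step 12 | 9-[6-(tert-butyldimethylsilyloxy)-13,14,15,16-tetranorlabd-6-en-12-yl]-9-borabicyclo[3.3.1]nonane | B1(CC[C@@H]3[C@@]4(C)CCCC(C)(C)[C@@H]4C(O[Si](C)(C)C(C)(C)C)=C[C@@H]3C)C2CCCC1CCC2
F11 | step 12 | methyl (2E)-3-(trifluoromethanesulfonyloxy)but-2-enoate | COC(=O)/C=C(\C)OS(=O)(=O)C(F)(F)F
F12 | step 12 | methyl (13E)-6-(tert-butyldimethylsilyloxy)labda-6,13-dien-15-oate | COC(=O)/C=C(\C)CC[C@@H]1[C@@]2(C)CCCC(C)(C)[C@@H]2C(O[Si](C)(C)C(C)(C)C)=C[C@@H]1C
F13 | step 15 | methyl (13S)-6-oxo-8α-(4,4,5,5-tetramethyl-1,3,2-dioxaborolan-2-yl)labdan-15-oate | COC(=O)C[C@@H](C)CC[C@@H]1[C@@]2(C)CCCC(C)(C)[C@@H]2C(=O)C[C@@]1(C)B3OC(C)(C)C(C)(C)O3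
A1 | alternative 1 | 3α-hydroxy-4,4,10-trimethyl-trans-decalin-6,8-dione (labdane numbering) | O=C1C[C@@]2(C)CC[C@@H](O)C(C)(C)[C@@H]2C(=O)C1
A2 | alternative 2 | methyl 6β-acetoxylabda-8(17),11E-dien-15-oate | COC(=O)C[C@@H](C)/C=C/[C@@H]1[C@@]2(C)CCCC(C)(C)[C@@H]2[C@H](OC(C)=O)CC1=C
A3 | alternative 3 | methyl 8α-(tert-butylperoxy)-6-oxolabdan-15-oate | COC(=O)C[C@@H](C)CC[C@@H]1[C@@]2(C)CCCC(C)(C)[C@@H]2C(=O)C[C@@]1(C)OOC(C)(C)C
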